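## Retrosynthetic overview

1. **Feature.** Unit 1 has benzo ring A, pyranone ring C and aryl ring B. Unit 2 has benzo ring D (C4a''–C8a''), pyranone ring E (O1'', C2'', C3'', C4'') and aryl ring F. C3' of unit 1 is bonded to C8'', which lies between the oxygen-bearing carbons C7'' and C8a''. With ring E removed, ring D is a 2-aryl-5-alkoxyresorcinol with a mirror plane through C8'' and C5'', so C4a'' and C6'' are the same position.
2. **Disconnection 1 (ring E, formed last).** C4a''–C4'', C4''–C3'' and O1''–C2'' are cut back to a C4a'' iodide, CO and 4-benzyloxyphenylacetylene. The C5'' oxygen stays benzylated, so only the C8a'' hydroxyl can close the ring.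
3. **Disconnection 2.** The C4a''–I bond goes back to the symmetric resorcinol. The C3'–C8'' bond goes back to a Negishi coupling of a ring-D zinc reagent, metalated between two MOM ethers, with the 3'-bromoflavone of unit 1.
4. **Disconnection 3 (ring C, formed first).** The 3'-bromoflavone comes from a 2'-hydroxychalcone, made from a monobenzylated acetophenone and 4-benzyloxy-3-bromobenzaldehyde.
5. **Order of rings.** Rings A, B, D and F are bought as arenes. Ring C closes in step 4 and ring E in step 10. Removal of all benzyl groups ends the route.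

Key step: step 10

Assumption: the target SMILES fixes no configuration at the C3'–C8'' axis and holds no stereocentre, so all biaryls are treated as racemic or interconverting rotamers and no axial control is attempted.

## Route

Step 1
Reactants: 1 2',6'-dihydroxy-4'-methoxyacetophenone
Product: 2 1-[2-(benzyloxy)-6-hydroxy-4-methoxyphenyl]ethan-1-one
Conditions: BnBr (1.05 equiv), K2CO3 (1.2 equiv), acetone, reflux
Reagents that add atoms: benzyl bromide, BrCc1ccccc1
Why: Williamson etherification of one of two equivalent phenols, which should stop at the monoether because the remaining hydroxyl is held in a hydrogen bond to the acetyl oxygen and is much less nucleophilic.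

Step 2
Reactants: 3 3-bromo-4-hydroxybenzaldehyde
Product: 4 4-(benzyloxy)-3-bromobenzaldehyde
Conditions: BnBr (1.1 equiv), K2CO3, DMF, rt
Reagents that add atoms: benzyl bromide, BrCc1ccccc1
Why: Williamson etherification of an acidic para-formyl phenol, the only alkylatable site in the molecule.

Step 3
Reactants: 2 1-[2-(benzyloxy)-6-hydroxy-4-methoxyphenyl]ethan-1-one; 4 4-(benzyloxy)-3-bromobenzaldehyde
Product: 5 (E)-1-[2-(benzyloxy)-6-hydroxy-4-methoxyphenyl]-3-[4-(benzyloxy)-3-bromophenyl]prop-2-en-1-one
Conditions: KOH (aq, 50 wt %), EtOH, rt; then dilute HCl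
Reagents that add atoms: none
Why: Claisen–Schmidt condensation of a methyl ketone enolate with a non-enolisable aldehyde, in which E1cB loss of water should give the conjugated E-alkene under thermodynamic control.

Step 4
Reactants: 5 (E)-1-[2-(benzyloxy)-6-hydroxy-4-methoxyphenyl]-3-[4-(benzyloxy)-3-bromophenyl]prop-2-en-1-one
Product: 6 5-(benzyloxy)-2-[4-(benzyloxy)-3-bromophenyl]-7-methoxy-4H-chromen-4-one
Conditions: I2 (10 mol %), DMSO, 130 °C
Reagents that add atoms: none
Why: Iodine-catalysed oxidative cyclisation of a 2'-hydroxychalcone (oxa-Michael closure of ring C, alpha-iodination and loss of HI, with DMSO re-oxidising the iodide), a standard flavone synthesis that leaves the aryl bromide and the benzyl ethers untouched.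

Step 5
Reactants: 7 phloroglucinol
Product: 8 3,5-bis(methoxymethoxy)phenol
Conditions: MOMCl (2.0 equiv), K2CO3 (2.5 equiv), acetone, 0 °C to rt; chromatography
Reagents that add atoms: chloromethyl methyl ether, COCCl
Why: Williamson-type O-alkylation with a hard electrophile that prefers oxygen over carbon, in which the three equivalent hydroxyls leave only the degree of alkylation to be sorted out by chromatography on a very cheap starting material.

Step 6
Reactants: 8 3,5-bis(methoxymethoxy)phenol
Product: 9 1-(benzyloxy)-3,5-bis(methoxymethoxy)benzene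
Conditions: BnBr (1.2 equiv), K2CO3, DMF, 50 °C
Reagents that add atoms: benzyl bromide, BrCc1ccccc1
Why: Williamson etherification of the single remaining phenol under basic conditions that the MOM acetals tolerate.

Step 7
Reactants: 9 1-(benzyloxy)-3,5-bis(methoxymethoxy)benzene; 6 5-(benzyloxy)-2-[4-(benzyloxy)-3-bromophenyl]-7-methoxy-4H-chromen-4-one
Product: 12 5-(benzyloxy)-2-{4-(benzyloxy)-3-[4-(benzyloxy)-2,6-bis(methoxymethoxy)phenyl]phenyl}-7-methoxy-4H-chromen-4-one, via aryllithium 10 (not isolated), via arylzinc chloride 11 (not isolated)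
Conditions: 9 (1.4 equiv), n-BuLi (1.4 equiv), THF, 0 °C; ZnCl2 (1.5 equiv), THF, 0 °C to rt; then 6, Pd2(dba)3 (2.5 mol %), RuPhos (10 mol %), THF, 65 °C
Reagents that add atoms: none
Why: Directed ortho-metalation at the one C–H flanked by two chelating MOM oxygens, transmetalation to zinc and Negishi coupling, where zinc is chosen because 2,4,6-trialkoxyaryl boron reagents protodeboronate easily in aqueous base, the arylzinc does not add to the chromenone, and bulky dialkylbiarylphosphine ligands are established for biaryls with three ortho substituents.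

Step 8
Reactants: 12 5-(benzyloxy)-2-{4-(benzyloxy)-3-[4-(benzyloxy)-2,6-bis(methoxymethoxy)phenyl]phenyl}-7-methoxy-4H-chromen-4-one
Product: 13 5-(benzyloxy)-2-{4-(benzyloxy)-3-[4-(benzyloxy)-2,6-dihydroxyphenyl]phenyl}-7-methoxy-4H-chromen-4-one
Conditions: HCl (3 M aq), MeOH–THF, 50 °C
Reagents that add atoms: none
Why: Acid-catalysed acetal exchange removes both phenolic MOM groups while the benzyl ethers, the methyl ether and ring C persist, and since ring D carries no pyranone yet the acid cannot cause any ring-opening isomerisation.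

Step 9
Reactants: 13 5-(benzyloxy)-2-{4-(benzyloxy)-3-[4-(benzyloxy)-2,6-dihydroxyphenyl]phenyl}-7-methoxy-4H-chromen-4-one
Product: 14 5-(benzyloxy)-2-{4-(benzyloxy)-3-[4-(benzyloxy)-2,6-dihydroxy-3-iodophenyl]phenyl}-7-methoxy-4H-chromen-4-one
Conditions: NIS (1.0 equiv, slow addition), MeCN–THF, −30 °C to 0 °C, dark
Reagents that add atoms: N-iodosuccinimide, O=C1CCC(=O)N1I
Why: Electrophilic aromatic iodination of ring D, by far the most electron-rich ring, whose two open positions (each ortho to one free hydroxyl, para to the other and ortho to the benzyloxy group) are equivalent, so that one monoiodide is possible and stoichiometry with low temperature should hold back a second substitution.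

Step 10
Reactants: 14 5-(benzyloxy)-2-{4-(benzyloxy)-3-[4-(benzyloxy)-2,6-dihydroxy-3-iodophenyl]phenyl}-7-methoxy-4H-chromen-4-one; 15 1-(benzyloxy)-4-ethynylbenzene
Product: 18 sequoiaflavone 5,4',5'',4'''-tetrabenzyl ether, via ynone 16 (not isolated), via enaminone 17 (not isolated)
Conditions: 15 (1.5 equiv), PdCl2(PPh3)2 (5 mol %), CO (20 bar), Et2NH–DMF, 100 °C, autoclave, no copper salt
Reagents that add atoms: carbon monoxide, [C-]#[O+]
Why: PdCl2(PPh3)2 is reduced in the amine/CO medium to zerovalent palladium, which inserts into the C4a''–I bond; migratory insertion of CO gives the aroyl complex of divalent palladium, the acetylide formed from 15 by Et2NH takes the place of iodide on it, and reductive elimination gives ynone 16 with the new C4a''–C4'' and C4''–C3'' bonds. Et2NH then adds to C2'' of 16 to give enaminone 17, and the C8a'' hydroxyl displaces the amine by addition–elimination at C2'', forming O1''–C2''. Ring E therefore closes in the 6-endo mode (6-endo-trig on 17), while direct 5-exo-dig attack of the phenoxide on C3'' of the ynone, the path to an aurone, is pre-empted by the faster amine addition. The closest known reaction type is the palladium-catalysed carbonylative coupling and cyclisation of 2-iodophenols with terminal arylacetylenes in a secondary amine, an established flavone synthesis, and no stereocentre is created. The selectivity needed is 8-aryl over 6-aryl annulation, and the substrate secures it because the acyl carbon on C4a'' has only one free ortho hydroxyl (on C8a'', next to the aryl-bearing C8''), the other ortho oxygen (C5'') being a benzyl ether and the C7'' hydroxyl being para and out of reach. CO uptake ahead of alkynylation is favoured by the CO pressure and by the absence of copper, and the basic medium together with the blocked C5'' oxygen excludes a Wessely–Moser-type opening and reclosure.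

Step 11
Reactants: 18 sequoiaflavone 5,4',5'',4'''-tetrabenzyl ether
Product: 19 sequoiaflavone
Conditions: H2 (1 atm), Pd/C (10 wt %), THF–MeOH, rt
Reagents that add atoms: none
Why: Catalytic hydrogenolysis cleaves the four aryl benzyl ethers under neutral, mild conditions that should spare the methyl ether and the cross-conjugated C2=C3 bonds of both pyranones and give the freed C5'' hydroxyl no chance of acid-induced isomerisation.

## Compound list

1 | 2',6'-dihydroxy-4'-methoxyacetophenone | CC(=O)c1c(O)cc(OC)cc1O | starting material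
2 | 1-[2-(benzyloxy)-6-hydroxy-4-methoxyphenyl]ethan-1-one | CC(=O)c1c(O)cc(OC)cc1OCc1ccccc1 | intermediate
3 | 3-bromo-4-hydroxybenzaldehyde | O=Cc1ccc(O)c(Br)c1 | starting material
4 | 4-(benzyloxy)-3-bromobenzaldehyde | O=Cc1ccc(OCc2ccccc2)c(Br)c1 | intermediate
5 | (E)-1-[2-(benzyloxy)-6-hydroxy-4-methoxyphenyl]-3-[4-(benzyloxy)-3-bromophenyl]prop-2-en-1-one | COc1cc(O)c(C(=O)/C=C/c2ccc(OCc3ccccc3)c(Br)c2)c(OCc2ccccc2)c1 | intermediate
6 | 5-(benzyloxy)-2-[4-(benzyloxy)-3-bromophenyl]-7-methoxy-4H-chromen-4-one | COc1cc(OCc2ccccc2)c2c(=O)cc(-c3ccc(OCc4ccccc4)c(Br)c3)oc2c1 | intermediate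
7 | phloroglucinol | Oc1cc(O)cc(O)c1 | starting material
8 | 3,5-bis(methoxymethoxy)phenol | COCOc1cc(O)cc(OCOC)c1 | intermediate
9 | 1-(benzyloxy)-3,5-bis(methoxymethoxy)benzene | COCOc1cc(OCOC)cc(OCc2ccccc2)c1 | intermediate
10 | [4-(benzyloxy)-2,6-bis(methoxymethoxy)phenyl]lithium | [Li]c1c(OCOC)cc(OCc2ccccc2)cc1OCOC | intermediate
11 | [4-(benzyloxy)-2,6-bis(methoxymethoxy)phenyl]zinc chloride | Cl[Zn]c1c(OCOC)cc(OCc2ccccc2)cc1OCOC | intermediate
12 | 5-(benzyloxy)-2-{4-(benzyloxy)-3-[4-(benzyloxy)-2,6-bis(methoxymethoxy)phenyl]phenyl}-7-methoxy-4H-chromen-4-one | COc1cc(OCc2ccccc2)c2c(=O)cc(-c3ccc(OCc4ccccc4)c(-c4c(OCOC)cc(OCc5ccccc5)cc4OCOC)c3)oc2c1 | intermediate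
13 | 5-(benzyloxy)-2-{4-(benzyloxy)-3-[4-(benzyloxy)-2,6-dihydroxyphenyl]phenyl}-7-methoxy-4H-chromen-4-one | COc1cc(OCc2ccccc2)c2c(=O)cc(-c3ccc(OCc4ccccc4)c(-c4c(O)cc(OCc5ccccc5)cc4O)c3)oc2c1 | intermediate
14 | 5-(benzyloxy)-2-{4-(benzyloxy)-3-[4-(benzyloxy)-2,6-dihydroxy-3-iodophenyl]phenyl}-7-methoxy-4H-chromen-4-one | COc1cc(OCc2ccccc2)c2c(=O)cc(-c3ccc(OCc4ccccc4)c(-c4c(O)cc(OCc5ccccc5)c(I)c4O)c3)oc2c1 | intermediate
15 | 1-(benzyloxy)-4-ethynylbenzene | C#Cc1ccc(OCc2ccccc2)cc1 | starting material
16 | 5-(benzyloxy)-2-{4-(benzyloxy)-3-[4-(benzyloxy)-3-{3-[4-(benzyloxy)phenyl]prop-2-ynoyl}-2,6-dihydroxyphenyl]phenyl}-7-methoxy-4H-chromen-4-one (ynone) | COc1cc(OCc2ccccc2)c2c(=O)cc(-c3ccc(OCc4ccccc4)c(-c4c(O)cc(OCc5ccccc5)c(C(=O)C#Cc5ccc(OCc6ccccc6)cc5)c4O)c3)oc2c1 | intermediate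
17 | 5-(benzyloxy)-2-{4-(benzyloxy)-3-[4-(benzyloxy)-3-{3-[4-(benzyloxy)phenyl]-3-(diethylamino)prop-2-enoyl}-2,6-dihydroxyphenyl]phenyl}-7-methoxy-4H-chromen-4-one (enaminone; push–pull alkene, geometry not fixed) | COc1cc(OCc2ccccc2)c2c(=O)cc(-c3ccc(OCc4ccccc4)c(-c4c(O)cc(OCc5ccccc5)c(C(=O)C=C(N(CC)CC)c5ccc(OCc6ccccc6)cc5)c4O)c3)oc2c1 | intermediate
18 | sequoiaflavone 5,4',5'',4'''-tetrabenzyl ether (C7'' hydroxyl free) | COc1cc(OCc2ccccc2)c2c(=O)cc(-c3ccc(OCc4ccccc4)c(-c4c(O)cc(OCc5ccccc5)c5c(=O)cc(-c6ccc(OCc7ccccc7)cc6)oc45)c3)oc2c1 | intermediate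
19 | sequoiaflavone | COc1cc(O)c2c(=O)cc(-c3ccc(O)c(-c4c(O)cc(O)c5c(=O)cc(-c6ccc(O)cc6)oc45)c3)oc2c1 | target

## Step count and risks

Total step count: 11.
Longest linear sequence: 8 steps (steps 1, 3, 4, 7, 8, 9, 10, 11).

**Step 10 (carbonylative annulation).**
- Risk: the C–I bond sits between two oxygen substituents on a very electron-rich ring, and CO slows palladium insertion further. Reductive loss of iodine, capture of the aroyl complex by diethylamine, and alkynylation without CO uptake followed by furan closure may then outrun ynone formation.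
- Fallback: it sets out from 14 and comes back at 19. Ring E is built by the chalcone route, and the iodine still fixes where the acyl carbon goes.
- Stille coupling of 14 with tributyl(1-ethoxyvinyl)stannane (PdCl2(PPh3)2, dioxane, 90 °C) should give the C4a''-(1-ethoxyvinyl)resorcinol F1. Dilute HCl in THF at rt hydrolyses it to the C4a''-acetylresorcinol F2.
- BnBr and K2CO3 in acetone should alkylate only the unchelated C7'' hydroxyl and give the C7''-benzyl ether F3.
- Claisen–Schmidt condensation with 4-(benzyloxy)benzaldehyde (KOH, EtOH–THF, rt) should give the chalcone F4.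
- I2 (10 mol %) in DMSO at 130 °C closes ring E through the C8a'' hydroxyl, the only free one, and gives sequoiaflavone 5,4',5'',7'',4'''-pentabenzyl ether F5. Hydrogenolysis under the conditions of step 11 leads to 19.

**Step 7 (metalation and Negishi coupling).**
- Risk: transmetalation and reductive elimination are slow at a palladium centre that carries two ortho-substituted aryl groups, so hydrodebromination and homocoupling gain ground. Misdirected metalation of 9, at the benzylic CH2 or next to the benzyloxy group, would also consume the organometallic reagent.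
- Fallback: it sets out from 6 and 9 and comes back at 12, with the roles of the two partners exchanged.
- Miyaura borylation of 6 (B2pin2, PdCl2(dppf), KOAc, dioxane, 90 °C) should give the flavone 3'-pinacolboronate F6.
- Aryllithium 10, made as in step 7, is quenched with I2 at −78 °C to give 5-(benzyloxy)-2-iodo-1,3-bis(methoxymethoxy)benzene F7. This iodide can be purified, so errors of lithiation are removed before the coupling.
- Suzuki–Miyaura coupling of F6 and F7 (Pd(OAc)2, SPhos, K3PO4, dioxane–H2O, 90 °C) should give 12. Boron now sits on the ring with a single ortho oxygen, where protodeboronation is slow.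

**Step 9 (monoiodination).**
- Risk: over-iodination, because one iodine hardly deactivates a free resorcinol, and loss or migration of iodine if traces of acid are present during handling.
- Fallback: it sets out from 12 and comes back at 14, with steps 8 and 9 in reversed order.
- NIS (1.05 equiv) in MeCN at rt iodinates the aryl ether 12 and should give the iodo bis(methoxymethyl) ether F8. Here a second substitution would have to occur on a less activated and already crowded ring.
- The MOM groups are then removed with catalytic HCl in MeOH–THF at 40 °C with short contact time, giving 14.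

## Further compounds

F1 | step 10 | C4a''-(1-ethoxyvinyl)resorcinol: 5-(benzyloxy)-2-{4-(benzyloxy)-3-[4-(benzyloxy)-3-(1-ethoxyethenyl)-2,6-dihydroxyphenyl]phenyl}-7-methoxy-4H-chromen-4-one | COc1cc(OCc2ccccc2)c2c(=O)cc(-c3ccc(OCc4ccccc4)c(-c4c(O)cc(OCc5ccccc5)c(C(=C)OCC)c4O)c3)oc2c1
F2 | step 10 | C4a''-acetylresorcinol: 2-{3-[3-acetyl-4-(benzyloxy)-2,6-dihydroxyphenyl]-4-(benzyloxy)phenyl}-5-(benzyloxy)-7-methoxy-4H-chromen-4-one | COc1cc(OCc2ccccc2)c2c(=O)cc(-c3ccc(OCc4ccccc4)c(-c4c(O)cc(OCc5ccccc5)c(C(C)=O)c4O)c3)oc2c1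
F3 | step 10 | C7''-benzyl ether: 2-{3-[3-acetyl-4,6-bis(benzyloxy)-2-hydroxyphenyl]-4-(benzyloxy)phenyl}-5-(benzyloxy)-7-methoxy-4H-chromen-4-one | COc1cc(OCc2ccccc2)c2c(=O)cc(-c3ccc(OCc4ccccc4)c(-c4c(OCc5ccccc5)cc(OCc5ccccc5)c(C(C)=O)c4O)c3)oc2c1
F4 | step 10 | chalcone: 5-(benzyloxy)-2-{4-(benzyloxy)-3-[4,6-bis(benzyloxy)-3-{(E)-3-[4-(benzyloxy)phenyl]prop-2-enoyl}-2-hydroxyphenyl]phenyl}-7-methoxy-4H-chromen-4-one | COc1cc(OCc2ccccc2)c2c(=O)cc(-c3ccc(OCc4ccccc4)c(-c4c(OCc5ccccc5)cc(OCc5ccccc5)c(C(=O)/C=C/c5ccc(OCc6ccccc6)cc5)c4O)c3)oc2c1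
F5 | step 10 | sequoiaflavone 5,4',5'',7'',4'''-pentabenzyl ether | COc1cc(OCc2ccccc2)c2c(=O)cc(-c3ccc(OCc4ccccc4)c(-c4c(OCc5ccccc5)cc(OCc5ccccc5)c5c(=O)cc(-c6ccc(OCc7ccccc7)cc6)oc45)c3)oc2c1
F6 | step 7 | flavone 3'-pinacolboronate: 5-(benzyloxy)-2-[4-(benzyloxy)-3-(4,4,5,5-tetramethyl-1,3,2-dioxaborolan-2-yl)phenyl]-7-methoxy-4H-chromen-4-one | COc1cc(OCc2ccccc2)c2c(=O)cc(-c3ccc(OCc4ccccc4)c(B4OC(C)(C)C(C)(C)O4)c3)oc2c1
F7 | step 7 | 5-(benzyloxy)-2-iodo-1,3-bis(methoxymethoxy)benzene | COCOc1cc(OCc2ccccc2)cc(OCOC)c1I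
F8 | step 9 | iodo bis(methoxymethyl) ether: 5-(benzyloxy)-2-{4-(benzyloxy)-3-[4-(benzyloxy)-3-iodo-2,6-bis(methoxymethoxy)phenyl]phenyl}-7-methoxy-4H-chromen-4-one | COc1cc(OCc2ccccc2)c2c(=O)cc(-c3ccc(OCc4ccccc4)c(-c4c(OCOC)cc(OCc5ccccc5)c(I)c4OCOC)c3)oc2c1
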